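**Retrosynthetic overview**

1. The strategy rests on C2 and C3 of the upper flavanone (ring C). C2 carries O1 and the catechol ring, C3 carries C8'' of the lower unit and the C4 carbonyl, and the two are cis. This is the pattern of a syn aldol, stored as a cis-3,4-disubstituted β-lactone.
2. The first ring formed is that β-lactone (temporary). It comes from a catalytic ketene–aldehyde [2+2] of a 2-fluoro-4,6-bis(benzyloxy)phenylketene with 3,4-bis(benzyloxy)benzaldehyde, which makes the C2–C3 bond and both centres.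
3. The second ring is ring C of the upper unit. A ring A aryllithium opens the lactone at its acyl carbon (C4–C4a bond), and the C2 alkoxide displaces the ring A fluorine (O1–C8a bond).
4. The third ring is the pyranone of the lower unit. With C4 masked as a silyl ether, the fluoroaryl ring on C3 is lithiated between F and OBn (C4a'') and acylated with an (S)-β-silyloxy Weinreb amide. The carbinol oxygen then displaces that fluorine (O1''–C8a'').
5. The end game is desilylation, oxidation at C4 and hydrogenolysis of seven benzyl ethers. Both fluoroarenes come from 5-fluororesorcinol through one aryl bromide.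

Key step: step 6

Remark: O-trimethylsilylquinine is written for step 6; if a test run shows that it gives the (3S,4S) lactone, O-trimethylsilylquinidine takes its place and nothing else changes.
Remark: the C4 carbinol centre of 13, 14 and 20–24 is temporary (erased in step 18); the all-cis epimer expected from step 8 is drawn, and its epimer would serve equally.

**Route**

Step 1
Reactants: 1 5-fluororesorcinol
Product: 2 1-fluoro-3,5-bis(benzyloxy)benzene
Conditions: BnBr, K2CO3, DMF, 60 °C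
Reagents that add atoms: benzyl bromide BrCc1ccccc1
Why: Williamson ether synthesis on both phenols under carbonate conditions that leave the aryl fluoride alone.

Step 2
Reactants: 2 1-fluoro-3,5-bis(benzyloxy)benzene
Product: 3 1-bromo-2-fluoro-4,6-bis(benzyloxy)benzene
Conditions: NBS (1.0 equiv), MeCN, 0 °C
Reagents that add atoms: N-bromosuccinimide O=C1CCC(=O)N1Br
Why: Electrophilic aromatic bromination should go para to one benzyloxy group and ortho to the other (next to the small fluorine) rather than into the crowded site between the two benzyloxy groups, as 1,3-dialkoxybenzenes do.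

Step 3
Reactants: 3 1-bromo-2-fluoro-4,6-bis(benzyloxy)benzene
Product: 4 ethyl [2-fluoro-4,6-bis(benzyloxy)phenyl]acetate
Conditions: BrCH2CO2Et, Zn dust (TMSCl-activated), THF, 40 °C; then 3, Pd2(dba)3 (2 mol%), XPhos (8 mol%), THF, 65 °C
Reagents that add atoms: ethyl bromoacetate CCOC(=O)CBr
Why: Negishi-type cross-coupling of the Reformatsky reagent (palladium-catalysed α-arylation of a zinc ester enolate) works under nearly neutral conditions that tolerate the aryl fluoride and benzyl ethers, and the bulky biarylphosphine handles the di-ortho-substituted bromide.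

Step 4
Reactants: 4 ethyl [2-fluoro-4,6-bis(benzyloxy)phenyl]acetate
Product: 5 [2-fluoro-4,6-bis(benzyloxy)phenyl]acetic acid
Conditions: LiOH·H2O, THF/MeOH/H2O, rt; then aq. HCl
Reagents that add atoms: lithium hydroxide [Li+].[OH-]
Why: Ester saponification; the unactivated aryl fluoride and the benzyl ethers are inert to hydroxide at room temperature.

Step 5
Reactants: 5 [2-fluoro-4,6-bis(benzyloxy)phenyl]acetic acid
Product: 6 [2-fluoro-4,6-bis(benzyloxy)phenyl]acetyl chloride
Conditions: (COCl)2, DMF (cat.), CH2Cl2, 0 °C to rt; volatiles removed, used crude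
Reagents that add atoms: oxalyl chloride O=C(Cl)C(=O)Cl
Why: Acid chloride formation through the Vilsmeier-type chloroiminium species, giving only gaseous by-products so that 6 can go straight into the key step.

Step 6
Reactants: 6 [2-fluoro-4,6-bis(benzyloxy)phenyl]acetyl chloride; 7 3,4-bis(benzyloxy)benzaldehyde
Product: 9 (3R,4R)-4-[3,4-bis(benzyloxy)phenyl]-3-[2-fluoro-4,6-bis(benzyloxy)phenyl]oxetan-2-one, via arylketene 8 (not isolated)
Conditions: O-trimethylsilylquinine (15 mol%), LiClO4 (1 equiv), iPr2NEt (2.5 equiv), CH2Cl2/Et2O, −78 °C, slow addition of 6; cold work-up, used at once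
Reagents that add atoms: none
Why: iPr2NEt dehydrochlorinates 6 to arylketene 8, O-trimethylsilylquinine adds to the ketene carbonyl carbon from the side away from the aryl group to give a Z ammonium enolate, this enolate adds to the lithium-bound aldehyde 7 through a closed chair-like transition state (the later C2–C3 bond), and the aldolate oxygen then attacks the acylammonium carbon in a 4-exo-trig closure that forms the oxetanone and frees the alkaloid. The closest known reaction is the cinchona alkaloid and lithium salt catalysed acyl halide–aldehyde cyclocondensation (a Wynberg-type ketene–aldehyde [2+2]) that gives cis-3,4-disubstituted β-lactones; an arylacetyl chloride paired with an electron-rich aromatic aldehyde stands at the limit of what this reaction has been used for. The lactone C3 centre (later flavanone C3) is set by the alkaloid, whose quinoline and quinuclidine units block one face of the bound enolate, and the lactone C4 centre (later C2) follows from the aldehyde aryl group lying equatorial in the chair with the Z enolate, which gives the syn aldolate and so the cis lactone. The step needs cis over trans, one enantiomer, and cross-reaction over ketene dimerisation: slow addition of 6 keeps the ketene concentration low, its two ortho substituents (F and OBn) slow its dimerisation, and the hindered base at −78 °C should leave the acidic C3–H of the product untouched.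

Step 7
Reactants: 3 1-bromo-2-fluoro-4,6-bis(benzyloxy)benzene; 9 (3R,4R)-4-[3,4-bis(benzyloxy)phenyl]-3-[2-fluoro-4,6-bis(benzyloxy)phenyl]oxetan-2-one
Product: 12 (2R,3R)-5,7-bis(benzyloxy)-2-[3,4-bis(benzyloxy)phenyl]-3-[2-fluoro-4,6-bis(benzyloxy)phenyl]chroman-4-one, via aryllithium 10 (not isolated), via lithium aldolate 11 (not isolated)
Conditions: 3 (1.05 equiv), n-BuLi, THF, −78 °C; added to 9, THF, −78 °C; then −78 to 0 °C; aq. NH4Cl at 0 °C
Reagents that add atoms: none
Why: Bromine–lithium exchange gives aryllithium 10, which should attack the strained lactone carbonyl (acyl substitution, forming the C4–C4a bond) faster than it deprotonates C3, and the lithium alkoxide released at C2 then displaces the fluorine ortho to the new ketone by intramolecular SNAr (six-membered ring, addition–elimination), so ring C closes with no bond to C2 or C3 broken and the cis relationship carried over.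

Step 8
Reactants: 12 (2R,3R)-5,7-bis(benzyloxy)-2-[3,4-bis(benzyloxy)phenyl]-3-[2-fluoro-4,6-bis(benzyloxy)phenyl]chroman-4-one
Product: 13 (2R,3S,4R)-5,7-bis(benzyloxy)-2-[3,4-bis(benzyloxy)phenyl]-3-[2-fluoro-4,6-bis(benzyloxy)phenyl]chroman-4-ol
Conditions: NaBH4, CeCl3·7H2O, THF/MeOH, −40 to 0 °C
Reagents that add atoms: none
Why: Luche reduction under nearly neutral conditions removes the carbonyl that makes C3–H acidic before any strong base is used, with hydride expected to enter anti to the pseudo-axial C3 aryl group to give the all-cis carbinol (a temporary centre).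

Step 9
Reactants: 13 (2R,3S,4R)-5,7-bis(benzyloxy)-2-[3,4-bis(benzyloxy)phenyl]-3-[2-fluoro-4,6-bis(benzyloxy)phenyl]chroman-4-ol
Product: 14 (2R,3R,4R)-5,7-bis(benzyloxy)-2-[3,4-bis(benzyloxy)phenyl]-4-(tert-butyldimethylsilyloxy)-3-[2-fluoro-4,6-bis(benzyloxy)phenyl]chromane
Conditions: TBSOTf, 2,6-lutidine, CH2Cl2, −40 to 0 °C
Reagents that add atoms: tert-butyldimethylsilyl triflate CC(C)(C)[Si](C)(C)OS(=O)(=O)C(F)(F)F
Why: Silylation of the hindered benzylic alcohol with the reactive triflate; a free C4 alkoxide would otherwise attack the fluorine of the neighbouring aryl ring in a five-membered SNAr once that ring is acylated.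

Step 10
Reactants: 15 4'-(benzyloxy)acetophenone
Product: 16 ethyl 3-[4-(benzyloxy)phenyl]-3-oxopropanoate
Conditions: NaH, (EtO)2CO, THF, reflux; then aq. HCl
Reagents that add atoms: diethyl carbonate CCOC(=O)OCC
Why: Crossed Claisen condensation of the ketone enolate with diethyl carbonate, driven by deprotonation of the β-keto ester.

Step 11
Reactants: 16 ethyl 3-[4-(benzyloxy)phenyl]-3-oxopropanoate
Product: 17 ethyl (3S)-3-[4-(benzyloxy)phenyl]-3-hydroxypropanoate
Conditions: RuCl[(S,S)-TsDPEN](p-cymene) (1 mol%), HCO2H/Et3N (5:2), 35 °C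
Reagents that add atoms: none
Why: Noyori–Ikariya asymmetric transfer hydrogenation of the aryl ketone, in which the (S,S) catalyst should set the (S) carbinol by the same aryl-directed hydride delivery as with acetophenone (the enantiomeric catalyst is used if a test shows the opposite sense).

Step 12
Reactants: 17 ethyl (3S)-3-[4-(benzyloxy)phenyl]-3-hydroxypropanoate
Product: 18 (3S)-3-[4-(benzyloxy)phenyl]-3-hydroxy-N-methoxy-N-methylpropanamide
Conditions: MeNH(OMe)·HCl, i-PrMgCl (3.2 equiv), THF, −20 to 0 °C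
Reagents that add atoms: N,O-dimethylhydroxylamine hydrochloride CNOC.Cl
Why: Aminolysis of the ester by the magnesium amide of N,O-dimethylhydroxylamine (Weinreb amide formation), with the β-hydroxyl present as its alkoxide so that elimination is held back.

Step 13
Reactants: 18 (3S)-3-[4-(benzyloxy)phenyl]-3-hydroxy-N-methoxy-N-methylpropanamide
Product: 19 (3S)-3-[4-(benzyloxy)phenyl]-N-methoxy-N-methyl-3-(triethylsilyloxy)propanamide
Conditions: TESCl, imidazole, DMF, 0 °C to rt
Reagents that add atoms: chlorotriethylsilane CC[Si](Cl)(CC)CC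
Why: Silylation of the secondary alcohol with a group that can later be removed in the presence of the C4 TBS ether.

Step 14
Reactants: 14 (2R,3R,4R)-5,7-bis(benzyloxy)-2-[3,4-bis(benzyloxy)phenyl]-4-(tert-butyldimethylsilyloxy)-3-[2-fluoro-4,6-bis(benzyloxy)phenyl]chromane; 19 (3S)-3-[4-(benzyloxy)phenyl]-N-methoxy-N-methyl-3-(triethylsilyloxy)propanamide
Product: 21 (3S)-3-[4-(benzyloxy)phenyl]-1-{2-fluoro-4,6-bis(benzyloxy)-3-[(2R,3R,4R)-5,7-bis(benzyloxy)-2-[3,4-bis(benzyloxy)phenyl]-4-(tert-butyldimethylsilyloxy)chroman-3-yl]phenyl}-3-(triethylsilyloxy)propan-1-one, via aryllithium 20 (not isolated)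
Conditions: LiTMP (from 2,2,6,6-tetramethylpiperidine and n-BuLi, 1.1 equiv), THF, −78 °C; then 19 (1.5 equiv), −78 to −60 °C; AcOH in THF at −78 °C
Reagents that add atoms: none
Why: The lithium amide removes the most acidic aryl proton, the only one flanked by fluorine and a benzyloxy group (directed ortho-metalation under acidity control, which spares the benzyl ethers and the sites between two oxygens), and aryllithium 20 is acylated by 19 through its chelated tetrahedral intermediate (Weinreb ketone synthesis), placing the C4'' carbonyl on C4a'' and bringing in C2'' with its configuration.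

Step 15
Reactants: 21 the β-triethylsilyloxy ketone of step 14
Product: 22 (3S)-3-[4-(benzyloxy)phenyl]-1-{2-fluoro-4,6-bis(benzyloxy)-3-[(2R,3R,4R)-5,7-bis(benzyloxy)-2-[3,4-bis(benzyloxy)phenyl]-4-(tert-butyldimethylsilyloxy)chroman-3-yl]phenyl}-3-hydroxypropan-1-one
Conditions: HF·pyridine, pyridine, THF, 0 °C
Reagents that add atoms: none
Why: Buffered fluoride desilylation removes the unhindered triethylsilyl ether much faster than the hindered benzylic TBS ether and is too mild to dehydrate the β-hydroxy ketone.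

Step 16
Reactants: 22 the β-hydroxy ketone of step 15
Product: 23 (2S)-5,7-bis(benzyloxy)-2-[4-(benzyloxy)phenyl]-8-{(2R,3R,4R)-5,7-bis(benzyloxy)-2-[3,4-bis(benzyloxy)phenyl]-4-(tert-butyldimethylsilyloxy)chroman-3-yl}chroman-4-one
Conditions: NaH (1.05 equiv), THF, 0 °C to rt
Reagents that add atoms: none
Why: Intramolecular SNAr of the carbinol alkoxide on the fluorine ortho to the ketone (six-membered ring, addition–elimination; the known route from 2-fluoroaryl β-hydroxy ketones to chroman-4-ones) forms O1''–C8a'' without touching the C2''–O bond, so the (S) configuration is retained.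

Step 17
Reactants: 23 the silyl-protected biflavonoid of step 16
Product: 24 (2S)-5,7-bis(benzyloxy)-2-[4-(benzyloxy)phenyl]-8-{(2R,3S,4R)-5,7-bis(benzyloxy)-2-[3,4-bis(benzyloxy)phenyl]-4-hydroxychroman-3-yl}chroman-4-one
Conditions: TBAF, AcOH (1:1), THF, rt to 45 °C
Reagents that add atoms: none
Why: Fluoride desilylation buffered with acetic acid is close to neutral, so the flavanone is not opened to its chalcone and the benzylic C4–O bond is not ionised.

Step 18
Reactants: 24 the C4 carbinol of step 17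
Product: 25 (2S)-5,7-bis(benzyloxy)-2-[4-(benzyloxy)phenyl]-8-{(2R,3R)-5,7-bis(benzyloxy)-2-[3,4-bis(benzyloxy)phenyl]-4-oxochroman-3-yl}chroman-4-one
Conditions: Dess–Martin periodinane, CH2Cl2, 0 °C to rt
Reagents that add atoms: none
Why: Dess–Martin oxidation returns the C4 ketone without base, so the now acidic C3–H next to it keeps its cis configuration.

Step 19
Reactants: 25 the heptabenzyl biflavanone of step 18
Product: 26 (2S)-8-[(2R,3R)-2-(3,4-dihydroxyphenyl)-5,7-dihydroxy-4-oxochroman-3-yl]-5,7-dihydroxy-2-(4-hydroxyphenyl)chroman-4-one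
Conditions: H2 (1 atm), Pd(OH)2/C, THF/MeOH, rt
Reagents that add atoms: none
Why: Catalytic hydrogenolysis cleaves the seven aryl benzyl ethers under neutral conditions that should leave both flavanone rings, C3 and C2'' as they are, provided the reaction is stopped when the last ether has gone.

**Compound list**

1 | 5-fluororesorcinol | Oc1cc(O)cc(F)c1 | starting material
2 | 1-fluoro-3,5-bis(benzyloxy)benzene | Fc1cc(OCc2ccccc2)cc(OCc2ccccc2)c1 | intermediate
3 | 1-bromo-2-fluoro-4,6-bis(benzyloxy)benzene | Brc1c(F)cc(OCc2ccccc2)cc1OCc1ccccc1 | intermediate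
4 | ethyl [2-fluoro-4,6-bis(benzyloxy)phenyl]acetate | CCOC(=O)Cc1c(F)cc(OCc2ccccc2)cc1OCc1ccccc1 | intermediate
5 | [2-fluoro-4,6-bis(benzyloxy)phenyl]acetic acid | OC(=O)Cc1c(F)cc(OCc2ccccc2)cc1OCc1ccccc1 | intermediate
6 | [2-fluoro-4,6-bis(benzyloxy)phenyl]acetyl chloride | O=C(Cl)Cc1c(F)cc(OCc2ccccc2)cc1OCc1ccccc1 | intermediate
7 | 3,4-bis(benzyloxy)benzaldehyde | O=Cc1ccc(OCc2ccccc2)c(OCc2ccccc2)c1 | starting material
8 | [2-fluoro-4,6-bis(benzyloxy)phenyl]ketene | O=C=Cc1c(F)cc(OCc2ccccc2)cc1OCc1ccccc1 | intermediate (not isolated)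
9 | (3R,4R)-4-[3,4-bis(benzyloxy)phenyl]-3-[2-fluoro-4,6-bis(benzyloxy)phenyl]oxetan-2-one (cis) | O=C1O[C@@H](c2ccc(OCc3ccccc3)c(OCc3ccccc3)c2)[C@H]1c1c(F)cc(OCc2ccccc2)cc1OCc1ccccc1 | intermediate
10 | 2-fluoro-4,6-bis(benzyloxy)phenyllithium | [Li]c1c(F)cc(OCc2ccccc2)cc1OCc1ccccc1 | intermediate (not isolated)
11 | lithium alkoxide of (2R,3R)-1,2-bis[2-fluoro-4,6-bis(benzyloxy)phenyl]-3-[3,4-bis(benzyloxy)phenyl]-3-hydroxypropan-1-one | O=C(c1c(F)cc(OCc2ccccc2)cc1OCc1ccccc1)[C@H](c1c(F)cc(OCc2ccccc2)cc1OCc1ccccc1)[C@@H](O[Li])c1ccc(OCc2ccccc2)c(OCc2ccccc2)c1 | intermediate (not isolated)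
12 | (2R,3R)-5,7-bis(benzyloxy)-2-[3,4-bis(benzyloxy)phenyl]-3-[2-fluoro-4,6-bis(benzyloxy)phenyl]chroman-4-one (2,3-cis) | O=C1c2c(OCc3ccccc3)cc(OCc3ccccc3)cc2O[C@@H](c2ccc(OCc3ccccc3)c(OCc3ccccc3)c2)[C@H]1c1c(F)cc(OCc2ccccc2)cc1OCc1ccccc1 | intermediate
13 | (2R,3S,4R)-5,7-bis(benzyloxy)-2-[3,4-bis(benzyloxy)phenyl]-3-[2-fluoro-4,6-bis(benzyloxy)phenyl]chroman-4-ol (all-cis) | O[C@H]1c2c(OCc3ccccc3)cc(OCc3ccccc3)cc2O[C@@H](c2ccc(OCc3ccccc3)c(OCc3ccccc3)c2)[C@H]1c1c(F)cc(OCc2ccccc2)cc1OCc1ccccc1 | intermediate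
14 | (2R,3R,4R)-5,7-bis(benzyloxy)-2-[3,4-bis(benzyloxy)phenyl]-4-(tert-butyldimethylsilyloxy)-3-[2-fluoro-4,6-bis(benzyloxy)phenyl]chromane | CC(C)(C)[Si](C)(C)O[C@H]1c2c(OCc3ccccc3)cc(OCc3ccccc3)cc2O[C@@H](c2ccc(OCc3ccccc3)c(OCc3ccccc3)c2)[C@H]1c1c(F)cc(OCc2ccccc2)cc1OCc1ccccc1 | intermediate
15 | 4'-(benzyloxy)acetophenone | CC(=O)c1ccc(OCc2ccccc2)cc1 | starting material
16 | ethyl 3-[4-(benzyloxy)phenyl]-3-oxopropanoate | CCOC(=O)CC(=O)c1ccc(OCc2ccccc2)cc1 | intermediate
17 | ethyl (3S)-3-[4-(benzyloxy)phenyl]-3-hydroxypropanoate | CCOC(=O)C[C@H](O)c1ccc(OCc2ccccc2)cc1 | intermediate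
18 | (3S)-3-[4-(benzyloxy)phenyl]-3-hydroxy-N-methoxy-N-methylpropanamide | CON(C)C(=O)C[C@H](O)c1ccc(OCc2ccccc2)cc1 | intermediate
19 | (3S)-3-[4-(benzyloxy)phenyl]-N-methoxy-N-methyl-3-(triethylsilyloxy)propanamide | CON(C)C(=O)C[C@H](O[Si](CC)(CC)CC)c1ccc(OCc2ccccc2)cc1 | intermediate
20 | aryllithium of 14, lithium on the fluoroaryl ring at the carbon between F and OBn | CC(C)(C)[Si](C)(C)O[C@H]1c2c(OCc3ccccc3)cc(OCc3ccccc3)cc2O[C@@H](c2ccc(OCc3ccccc3)c(OCc3ccccc3)c2)[C@H]1c1c(F)c([Li])c(OCc2ccccc2)cc1OCc1ccccc1 | intermediate (not isolated)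
21 | (3S)-3-[4-(benzyloxy)phenyl]-1-{2-fluoro-4,6-bis(benzyloxy)-3-[(2R,3R,4R)-5,7-bis(benzyloxy)-2-[3,4-bis(benzyloxy)phenyl]-4-(tert-butyldimethylsilyloxy)chroman-3-yl]phenyl}-3-(triethylsilyloxy)propan-1-one | CC(C)(C)[Si](C)(C)O[C@H]1c2c(OCc3ccccc3)cc(OCc3ccccc3)cc2O[C@@H](c2ccc(OCc3ccccc3)c(OCc3ccccc3)c2)[C@H]1c1c(F)c(C(=O)C[C@H](O[Si](CC)(CC)CC)c2ccc(OCc3ccccc3)cc2)c(OCc2ccccc2)cc1OCc1ccccc1 | intermediate
22 | (3S)-3-[4-(benzyloxy)phenyl]-1-{2-fluoro-4,6-bis(benzyloxy)-3-[(2R,3R,4R)-5,7-bis(benzyloxy)-2-[3,4-bis(benzyloxy)phenyl]-4-(tert-butyldimethylsilyloxy)chroman-3-yl]phenyl}-3-hydroxypropan-1-one | CC(C)(C)[Si](C)(C)O[C@H]1c2c(OCc3ccccc3)cc(OCc3ccccc3)cc2O[C@@H](c2ccc(OCc3ccccc3)c(OCc3ccccc3)c2)[C@H]1c1c(F)c(C(=O)C[C@H](O)c2ccc(OCc3ccccc3)cc2)c(OCc2ccccc2)cc1OCc1ccccc1 | intermediate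
23 | (2S)-5,7-bis(benzyloxy)-2-[4-(benzyloxy)phenyl]-8-{(2R,3R,4R)-5,7-bis(benzyloxy)-2-[3,4-bis(benzyloxy)phenyl]-4-(tert-butyldimethylsilyloxy)chroman-3-yl}chroman-4-one | O=C1C[C@@H](c2ccc(OCc3ccccc3)cc2)Oc2c1c(OCc1ccccc1)cc(OCc1ccccc1)c2[C@H]1[C@@H](O[Si](C)(C)C(C)(C)C)c2c(OCc3ccccc3)cc(OCc3ccccc3)cc2O[C@H]1c1ccc(OCc2ccccc2)c(OCc2ccccc2)c1 | intermediate
24 | (2S)-5,7-bis(benzyloxy)-2-[4-(benzyloxy)phenyl]-8-{(2R,3S,4R)-5,7-bis(benzyloxy)-2-[3,4-bis(benzyloxy)phenyl]-4-hydroxychroman-3-yl}chroman-4-one | O=C1C[C@@H](c2ccc(OCc3ccccc3)cc2)Oc2c1c(OCc1ccccc1)cc(OCc1ccccc1)c2[C@H]1[C@@H](O)c2c(OCc3ccccc3)cc(OCc3ccccc3)cc2O[C@H]1c1ccc(OCc2ccccc2)c(OCc2ccccc2)c1 | intermediate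
25 | (2S)-5,7-bis(benzyloxy)-2-[4-(benzyloxy)phenyl]-8-{(2R,3R)-5,7-bis(benzyloxy)-2-[3,4-bis(benzyloxy)phenyl]-4-oxochroman-3-yl}chroman-4-one | O=C1C[C@@H](c2ccc(OCc3ccccc3)cc2)Oc2c1c(OCc1ccccc1)cc(OCc1ccccc1)c2[C@H]1C(=O)c2c(OCc3ccccc3)cc(OCc3ccccc3)cc2O[C@H]1c1ccc(OCc2ccccc2)c(OCc2ccccc2)c1 | intermediate
26 | (2S)-8-[(2R,3R)-2-(3,4-dihydroxyphenyl)-5,7-dihydroxy-4-oxochroman-3-yl]-5,7-dihydroxy-2-(4-hydroxyphenyl)chroman-4-one | O=C1C[C@@H](c2ccc(O)cc2)Oc2c1c(O)cc(O)c2[C@H]1C(=O)c2c(O)cc(O)cc2O[C@H]1c1ccc(O)c(O)c1 | target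

**Step count**

Total: 19 steps. Longest linear sequence: 15 steps (steps 1–9 and 14–19, from 5-fluororesorcinol); the Weinreb amide 19 is made in 4 steps (10–13).

**Steps most likely to fail**

Step 6 (key step). The ammonium enolate may add too slowly to the electron-rich aldehyde, so that ketene dimerisation takes over. The cis lactone may be epimerised at C3 by the amine. The electron-rich 4-aryl lactone may ionise at C4 and lose CO2 during work-up. The fallback is an auxiliary-controlled syn aldol, setting out from acid 5 and aldehyde 7 and coming back at lactone 9. Acid 5 is converted through its pivaloyl mixed anhydride (PivCl, Et3N; then the lithium salt of (R)-4-benzyloxazolidin-2-one, THF, −78 °C) into the imide (4R)-4-benzyl-3-{[2-fluoro-4,6-bis(benzyloxy)phenyl]acetyl}oxazolidin-2-one F1. Its Z boron enolate (Bu2BOTf, iPr2NEt, CH2Cl2, −78 °C) should add to 7 through the Evans chair transition state to give the syn aldol imide (4R)-4-benzyl-3-{(2R,3R)-3-[3,4-bis(benzyloxy)phenyl]-2-[2-fluoro-4,6-bis(benzyloxy)phenyl]-3-hydroxypropanoyl}oxazolidin-2-one F2. Cleavage with LiOH/H2O2 (THF/H2O, 0 °C) should give (2R,3R)-3-[3,4-bis(benzyloxy)phenyl]-2-[2-fluoro-4,6-bis(benzyloxy)phenyl]-3-hydroxypropanoic acid F3. Carboxyl activation (PhSO2Cl, pyridine, 0 °C) then closes the β-lactone with retention at both centres, giving 9.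

Step 7. The aryllithium may deprotonate C3 of the lactone instead of attacking its carbonyl. The crowded lithium aldolate may undergo retro-aldol cleavage before ring closure, which would scramble both centres. The ortho-fluoroaryllithium may lose LiF on warming. The fallback separates acyl transfer from ring closure, setting out from 9 (and 3) and coming back at 12. Lactone 9 is opened with MeNH(OMe)·HCl and Me2AlCl (CH2Cl2, −30 °C) to (2R,3R)-3-[3,4-bis(benzyloxy)phenyl]-2-[2-fluoro-4,6-bis(benzyloxy)phenyl]-3-hydroxy-N-methoxy-N-methylpropanamide F4. Silylation (TESOTf, 2,6-lutidine) gives (2R,3R)-3-[3,4-bis(benzyloxy)phenyl]-2-[2-fluoro-4,6-bis(benzyloxy)phenyl]-N-methoxy-N-methyl-3-(triethylsilyloxy)propanamide F5. Aryllithium 10 (from 3, −78 °C) adds to F5 through the chelated tetrahedral intermediate, so that no alkoxide sits β to a ketone, giving (2R,3R)-1,2-bis[2-fluoro-4,6-bis(benzyloxy)phenyl]-3-[3,4-bis(benzyloxy)phenyl]-3-(triethylsilyloxy)propan-1-one F6. A substoichiometric amount of TBAF (THF, −20 °C) then removes the silyl group; the alkoxide closes ring C by SNAr and returns fluoride, giving 12.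

Step 16. The ketone enolate may expel hydroxide (E1cB) to give a chalcone that cannot recyclise because it carries fluorine in place of a phenol. Retro-aldol cleavage may compete with the SNAr. The fallback is the classical chalcone route, setting out from 14 and coming back at 23. Lithiation of 14 as in step 14 and acylation with N-methoxy-N-methylacetamide give the 3-acetyl derivative of 14 (acetyl on the fluoroaryl ring between F and OBn) F7. 2-(Methylsulfonyl)ethanol and NaH in DMF replace the activated fluorine by hydroxyl, giving the 2-hydroxy-3-acetyl analogue of 14 F8. Claisen–Schmidt condensation with 4-(benzyloxy)benzaldehyde (KOH, EtOH) gives the (E)-2'-hydroxychalcone F9. Oxa-Michael cyclisation (NaOAc, EtOH, reflux) gives 23 together with the (2''R) epimer of 23 F10. The two are diastereomers and are separated by chromatography; F10 is re-equilibrated under the same conditions, while the C4 silyl ether keeps C3 fixed.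

**Further compounds**

F1 | step 6 | (4R)-4-benzyl-3-{[2-fluoro-4,6-bis(benzyloxy)phenyl]acetyl}oxazolidin-2-one | O=C(Cc1c(F)cc(OCc2ccccc2)cc1OCc1ccccc1)N1[C@H](Cc2ccccc2)COC1=O
F2 | step 6 | (4R)-4-benzyl-3-{(2R,3R)-3-[3,4-bis(benzyloxy)phenyl]-2-[2-fluoro-4,6-bis(benzyloxy)phenyl]-3-hydroxypropanoyl}oxazolidin-2-one | O=C([C@H](c1c(F)cc(OCc2ccccc2)cc1OCc1ccccc1)[C@@H](O)c1ccc(OCc2ccccc2)c(OCc2ccccc2)c1)N1[C@H](Cc2ccccc2)COC1=O
F3 | step 6 | (2R,3R)-3-[3,4-bis(benzyloxy)phenyl]-2-[2-fluoro-4,6-bis(benzyloxy)phenyl]-3-hydroxypropanoic acid | OC(=O)[C@H](c1c(F)cc(OCc2ccccc2)cc1OCc1ccccc1)[C@@H](O)c1ccc(OCc2ccccc2)c(OCc2ccccc2)c1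
F4 | step 7 | (2R,3R)-3-[3,4-bis(benzyloxy)phenyl]-2-[2-fluoro-4,6-bis(benzyloxy)phenyl]-3-hydroxy-N-methoxy-N-methylpropanamide | CON(C)C(=O)[C@H](c1c(F)cc(OCc2ccccc2)cc1OCc1ccccc1)[C@@H](O)c1ccc(OCc2ccccc2)c(OCc2ccccc2)c1
F5 | step 7 | (2R,3R)-3-[3,4-bis(benzyloxy)phenyl]-2-[2-fluoro-4,6-bis(benzyloxy)phenyl]-N-methoxy-N-methyl-3-(triethylsilyloxy)propanamide | CON(C)C(=O)[C@H](c1c(F)cc(OCc2ccccc2)cc1OCc1ccccc1)[C@@H](O[Si](CC)(CC)CC)c1ccc(OCc2ccccc2)c(OCc2ccccc2)c1
F6 | step 7 | (2R,3R)-1,2-bis[2-fluoro-4,6-bis(benzyloxy)phenyl]-3-[3,4-bis(benzyloxy)phenyl]-3-(triethylsilyloxy)propan-1-one | O=C(c1c(F)cc(OCc2ccccc2)cc1OCc1ccccc1)[C@H](c1c(F)cc(OCc2ccccc2)cc1OCc1ccccc1)[C@@H](O[Si](CC)(CC)CC)c1ccc(OCc2ccccc2)c(OCc2ccccc2)c1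
F7 | step 16 | 3-acetyl derivative of 14 (acetyl on the fluoroaryl ring between F and OBn) | CC(C)(C)[Si](C)(C)O[C@H]1c2c(OCc3ccccc3)cc(OCc3ccccc3)cc2O[C@@H](c2ccc(OCc3ccccc3)c(OCc3ccccc3)c2)[C@H]1c1c(F)c(C(C)=O)c(OCc2ccccc2)cc1OCc1ccccc1
F8 | step 16 | 2-hydroxy-3-acetyl analogue of 14 (hydroxyl in place of fluorine) | CC(C)(C)[Si](C)(C)O[C@H]1c2c(OCc3ccccc3)cc(OCc3ccccc3)cc2O[C@@H](c2ccc(OCc3ccccc3)c(OCc3ccccc3)c2)[C@H]1c1c(O)c(C(C)=O)c(OCc2ccccc2)cc1OCc1ccccc1
F9 | step 16 | (E)-2'-hydroxychalcone from F8 and 4-(benzyloxy)benzaldehyde | CC(C)(C)[Si](C)(C)O[C@H]1c2c(OCc3ccccc3)cc(OCc3ccccc3)cc2O[C@@H](c2ccc(OCc3ccccc3)c(OCc3ccccc3)c2)[C@H]1c1c(O)c(C(=O)/C=C/c2ccc(OCc3ccccc3)cc2)c(OCc2ccccc2)cc1OCc1ccccc1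
F10 | step 16 | (2''R) epimer of 23 | O=C1C[C@H](c2ccc(OCc3ccccc3)cc2)Oc2c1c(OCc1ccccc1)cc(OCc1ccccc1)c2[C@H]1[C@@H](O[Si](C)(C)C(C)(C)C)c2c(OCc3ccccc3)cc(OCc3ccccc3)cc2O[C@H]1c1ccc(OCc2ccccc2)c(OCc2ccccc2)c1
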